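**Plan**
- Numbering: C1 is the ketone carbon, C2 and C3 carry the methyls, C4 is the diaryl methine; ring A is the fused benzene ring, ring B the ketone ring. C3 (CH3) and C4 (aryl, benzylic to ring A) are adjacent and trans, the signature of an anti methyl-arylation of a C3=C4 styrene-type bond. C3–CH3 and C4–aryl are therefore cut in one operation.
- Further cuts: the C6 O–CH3 bond (both ring A oxygens travel as benzyl ethers), C1=O back to a silyl-protected carbinol, then C2–CH3 together with the C1–O bridge bond back to a meso 1,4-epoxy-1,4-dihydronaphthalene, and this back to an aryne from catechol plus furan.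
- Forward: ring A comes from catechol. Ring B is built by aryne–furan [4+2] cycloaddition as an oxygen-bridged bicycle and opened with dimethylzinc to a cis-2-methyl-1,2-dihydronaphthalen-1-ol. The three-component coupling then adds CH3 and 3,4-dimethoxyphenyl across C3=C4 without closing a ring. Oxidation at C1, debenzylation and C6 O-methylation finish the route.
- Stereochemistry: C2 comes from catalyst control (palladium/Tol-BINAP desymmetrisation of the meso oxabicycle). C3 and C4 come from substrate control in the key step (CH3 anti to the C2 methyl and the cis C1 silyloxy group, aryl anti to the new C3 methyl). The C1 carbinol centre is a temporary control element, erased on oxidation.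

Key step: step 6

In step 4 the enantiomer of Tol-BINAP is the one that delivers the (1R,2R) carbinol.

**Route**

Step 1
Reactants: 1 catechol
Product: 2 4,5-dibromobenzene-1,2-diol
Conditions: Br2 (2.05 equiv), AcOH–CHCl3, 0 °C → rt
Reagents that add atoms: bromine, BrBr
Why: Electrophilic aromatic bromination in which each hydroxyl directs para, so two equivalents of bromine should stop at the 4,5-dibromide.

Step 2
Reactants: 2 4,5-dibromobenzene-1,2-diol
Product: 3 1,2-bis(benzyloxy)-4,5-dibromobenzene
Conditions: BnBr (2.2 equiv), K2CO3 (2.5 equiv), DMF, 60 °C, N2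
Reagents that add atoms: benzyl bromide, BrCc1ccccc1
Why: Williamson ether synthesis on both phenols; the benzyl ethers tolerate the organolithium, organozinc and nickel/zinc steps and leave together by hydrogenolysis at the end.

Step 3
Reactants: 3 1,2-bis(benzyloxy)-4,5-dibromobenzene, 4 furan
Product: 7 meso-6,7-bis(benzyloxy)-1,4-dihydro-1,4-epoxynaphthalene, via 2-bromo-4,5-bis(benzyloxy)phenyllithium 5 (not isolated), via 4,5-bis(benzyloxy)benzyne 6 (not isolated)
Conditions: n-BuLi (1.1 equiv, slow addition), furan (5 equiv), THF, −78 °C → rt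
Reagents that add atoms: none
Why: Bromine–lithium exchange and loss of LiBr give the aryne, which furan traps in a Diels–Alder reaction to form the carbon skeleton of ring B as an oxygen-bridged bicycle; the two identical benzyloxy groups on ring A make the adduct meso.

Step 4
Reactants: 7 meso-6,7-bis(benzyloxy)-1,4-dihydro-1,4-epoxynaphthalene, 8 dimethylzinc
Product: 10 (1R,2R)-6,7-bis(benzyloxy)-2-methyl-1,2-dihydronaphthalen-1-ol, via methylzinc alkoxide of the ring-opened carbinol 9 (not isolated)
Conditions: PdCl2(MeCN)2 (5 mol%), Tol-BINAP (5 mol%; ligand enantiomer chosen for the drawn configuration), Me2Zn (1.5 equiv), CH2Cl2, rt; then H2O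
Reagents that add atoms: none
Why: Palladium-catalysed enantioselective alkylative ring opening of an oxabenzonorbornadiene with a dialkylzinc, in which a cationic methylpalladium species (divalent palladium) adds syn across the strained alkene from the exo face and β-oxygen elimination opens the bridge, so that methyl and oxygen end up cis while the chiral bisphosphine chooses between the two enantiotopic alkene carbons and thereby sets C2 (R) and C1 (R).

Step 5
Reactants: 10 (1R,2R)-6,7-bis(benzyloxy)-2-methyl-1,2-dihydronaphthalen-1-ol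
Product: 11 (1R,2R)-6,7-bis(benzyloxy)-1-(tert-butyldimethylsilyloxy)-2-methyl-1,2-dihydronaphthalene (cis)
Conditions: TBSCl (1.3 equiv), imidazole (2.5 equiv), DMF, rt
Reagents that add atoms: tert-butyldimethylsilyl chloride, CC(C)(C)[Si](C)(C)Cl
Why: Imidazole-promoted silylation of a secondary alcohol under basic conditions that avoid ionisation of the electron-rich benzylic carbinol; the bulky silyl ether blocks dehydration to the naphthalene and adds shielding to the face already occupied by the C2 methyl.

Step 6
Reactants: 11 (1R,2R)-6,7-bis(benzyloxy)-1-(tert-butyldimethylsilyloxy)-2-methyl-1,2-dihydronaphthalene, 12 4-bromo-1,2-dimethoxybenzene, 13 N-acetoxyphthalimide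
Product: 14 (1R,2R,3S,4R)-6,7-bis(benzyloxy)-1-(tert-butyldimethylsilyloxy)-4-(3,4-dimethoxyphenyl)-2,3-dimethyl-1,2,3,4-tetrahydronaphthalene
Conditions: NiBr2·glyme (10 mol%), 4,4'-di-tert-butyl-2,2'-bipyridine (15 mol%), Zn powder (3 equiv), 12 (3 equiv), 13 (3 equiv, slow addition), DMA, 25 °C
Reagents that add atoms: none
Why: Proposed new method: single-electron reduction of 13 (by low-valent nickel or zinc) expels phthalimide anion and CO2 and leaves a methyl radical, which adds to C3 because that end of the C3=C4 bond leads to the C4 benzylic radical delocalised into ring A and its para benzyloxy group; oxidative addition of 12 to zerovalent nickel gives an aryl nickel bromide (divalent nickel) that captures this radical, reductive elimination from the trivalent nickel species forms C4–aryl, and zinc returns the resulting monovalent nickel to the zerovalent state. The closest known reaction type is the nickel-catalysed reductive three-component alkyl-arylation of alkenes with redox-active esters or alkyl halides and aryl halides, which is established for terminal activated alkenes and for secondary or tertiary radicals but not for methyl radical addition to a cyclic 1,2-disubstituted styrene. No ring is closed; two C–C bonds and two stereocentres are formed. C3 is set by substrate control, the cis C2 methyl and the (preferentially pseudoaxial) C1 silyloxy group covering one face so that the methyl radical enters from the other (2,3-trans), and C4 is set at the nickel stage, where capture and reductive elimination take place on the face away from the new C3 methyl (3,4-trans), reversible radical capture letting the less crowded trans organonickel species go on to product. The selectivities needed are addition at C3 and not C4 (secured by benzylic stabilisation of the C4 radical) and three-component coupling over direct methyl–aryl coupling (addressed by slow addition of 13, which keeps the methyl radical concentration low relative to the alkene, and by an excess of 12 and 13); the benzylic silyl ether and the benzyl ethers are expected to be inert to nickel/zinc in DMA.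

Step 7
Reactants: 14 (1R,2R,3S,4R)-6,7-bis(benzyloxy)-1-(tert-butyldimethylsilyloxy)-4-(3,4-dimethoxyphenyl)-2,3-dimethyl-1,2,3,4-tetrahydronaphthalene
Product: 15 (1R,2R,3S,4R)-6,7-bis(benzyloxy)-4-(3,4-dimethoxyphenyl)-2,3-dimethyl-1,2,3,4-tetrahydronaphthalen-1-ol
Conditions: TBAF (1.5 equiv), THF, 0 °C → rt; aqueous work-up
Reagents that add atoms: none
Why: Fluoride-mediated silyl ether cleavage driven by the Si–F bond, under non-acidic conditions that leave the benzyl ethers and both benzylic positions untouched.

Step 8
Reactants: 15 (1R,2R,3S,4R)-6,7-bis(benzyloxy)-4-(3,4-dimethoxyphenyl)-2,3-dimethyl-1,2,3,4-tetrahydronaphthalen-1-ol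
Product: 16 (2R,3S,4R)-6,7-bis(benzyloxy)-4-(3,4-dimethoxyphenyl)-2,3-dimethyl-3,4-dihydronaphthalen-1(2H)-one
Conditions: Dess–Martin periodinane (1.3 equiv), CH2Cl2, 0 °C → rt
Reagents that add atoms: none
Why: Dess–Martin oxidation of the secondary benzylic alcohol to the aryl ketone removes the C1 centre, which served only as a control element, and any enolisation at C2 would return the more stable 2,3-trans arrangement.

Step 9
Reactants: 16 (2R,3S,4R)-6,7-bis(benzyloxy)-4-(3,4-dimethoxyphenyl)-2,3-dimethyl-3,4-dihydronaphthalen-1(2H)-one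
Product: 17 (2R,3S,4R)-4-(3,4-dimethoxyphenyl)-6,7-dihydroxy-2,3-dimethyl-3,4-dihydronaphthalen-1(2H)-one
Conditions: H2 (1 atm), 10% Pd/C, EtOAc–MeOH, rt; handled under N2 and used directly
Reagents that add atoms: none
Why: Catalytic hydrogenolysis of the two benzyl aryl ethers, which at one atmosphere in a neutral solvent should not reduce the electron-rich aryl ketone or touch the C4–aryl bond.

Step 10
Reactants: 17 (2R,3S,4R)-4-(3,4-dimethoxyphenyl)-6,7-dihydroxy-2,3-dimethyl-3,4-dihydronaphthalen-1(2H)-one
Product: 18 epischisandrone, (2R,3S,4R)-4-(3,4-dimethoxyphenyl)-7-hydroxy-6-methoxy-2,3-dimethyl-3,4-dihydronaphthalen-1(2H)-one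
Conditions: MeI (1.05 equiv), Li2CO3 (1.5 equiv), DMF, 40 °C, N2
Reagents that add atoms: iodomethane, CI
Why: Regioselective Williamson methylation: the C6 hydroxyl is para to the C1 carbonyl and therefore the more acidic one, so a weak carbonate base forms essentially only that phenoxide (as in the 4-O-alkylation of 3,4-dihydroxybenzaldehyde), and Li2CO3 is too weak to enolise C2.

**Compound list**

1 | catechol (benzene-1,2-diol) | Oc1ccccc1O | starting material
2 | 4,5-dibromobenzene-1,2-diol | Oc1cc(Br)c(Br)cc1O | intermediate
3 | 1,2-bis(benzyloxy)-4,5-dibromobenzene | Brc1cc(OCc2ccccc2)c(OCc2ccccc2)cc1Br | intermediate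
4 | furan | c1ccoc1 | starting material
5 | 2-bromo-4,5-bis(benzyloxy)phenyllithium (formed in the flask) | [Li]c1cc(OCc2ccccc2)c(OCc2ccccc2)cc1Br | intermediate
6 | 4,5-bis(benzyloxy)benzyne (formed in the flask) | c1ccccc1COC1=CC#CC=C1OCc1ccccc1 | intermediate
7 | meso-(1R,4S)-6,7-bis(benzyloxy)-1,4-dihydro-1,4-epoxynaphthalene | c1ccccc1COc1cc2c(cc1OCc1ccccc1)[C@H]1C=C[C@@H]2O1 | intermediate
8 | dimethylzinc | C[Zn]C | starting material
9 | methylzinc (1R,2R)-6,7-bis(benzyloxy)-2-methyl-1,2-dihydronaphthalen-1-olate (formed in the flask) | c1ccccc1COc1cc2c(cc1OCc1ccccc1)[C@H](O[Zn]C)[C@H](C)C=C2 | intermediate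
10 | (1R,2R)-6,7-bis(benzyloxy)-2-methyl-1,2-dihydronaphthalen-1-ol (cis) | c1ccccc1COc1cc2c(cc1OCc1ccccc1)[C@H](O)[C@H](C)C=C2 | intermediate
11 | (1R,2R)-6,7-bis(benzyloxy)-1-(tert-butyldimethylsilyloxy)-2-methyl-1,2-dihydronaphthalene (cis) | c1ccccc1COc1cc2c(cc1OCc1ccccc1)[C@H](O[Si](C)(C)C(C)(C)C)[C@H](C)C=C2 | intermediate
12 | 4-bromo-1,2-dimethoxybenzene | COc1ccc(Br)cc1OC | starting material
13 | N-acetoxyphthalimide | CC(=O)ON1C(=O)c2ccccc2C1=O | starting material
14 | (1R,2R,3S,4R)-6,7-bis(benzyloxy)-1-(tert-butyldimethylsilyloxy)-4-(3,4-dimethoxyphenyl)-2,3-dimethyl-1,2,3,4-tetrahydronaphthalene | c1ccccc1COc1cc2c(cc1OCc1ccccc1)[C@H](O[Si](C)(C)C(C)(C)C)[C@H](C)[C@@H](C)[C@@H]2c1ccc(OC)c(OC)c1 | intermediate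
15 | (1R,2R,3S,4R)-6,7-bis(benzyloxy)-4-(3,4-dimethoxyphenyl)-2,3-dimethyl-1,2,3,4-tetrahydronaphthalen-1-ol | c1ccccc1COc1cc2c(cc1OCc1ccccc1)[C@H](O)[C@H](C)[C@@H](C)[C@@H]2c1ccc(OC)c(OC)c1 | intermediate
16 | (2R,3S,4R)-6,7-bis(benzyloxy)-4-(3,4-dimethoxyphenyl)-2,3-dimethyl-3,4-dihydronaphthalen-1(2H)-one | c1ccccc1COc1cc2c(cc1OCc1ccccc1)C(=O)[C@H](C)[C@@H](C)[C@@H]2c1ccc(OC)c(OC)c1 | intermediate
17 | (2R,3S,4R)-4-(3,4-dimethoxyphenyl)-6,7-dihydroxy-2,3-dimethyl-3,4-dihydronaphthalen-1(2H)-one | Oc1cc2c(cc1O)C(=O)[C@H](C)[C@@H](C)[C@@H]2c1ccc(OC)c(OC)c1 | intermediate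
18 | epischisandrone, (2R,3S,4R)-4-(3,4-dimethoxyphenyl)-7-hydroxy-6-methoxy-2,3-dimethyl-3,4-dihydronaphthalen-1(2H)-one | COc1cc2c(cc1O)C(=O)[C@H](C)[C@@H](C)[C@@H]2c1ccc(OC)c(OC)c1 | target

**Step count and risks**

Total steps: 10. Longest linear sequence: 10 steps (from 1 to 18); 4, 8, 12 and 13 are commercial and enter directly.

Step 6 (proposed new method). What may go wrong: interception of the methyl radical by the aryl nickel species before it adds to the hindered internal alkene (direct methyl–aryl coupling), β-hydride elimination of the benzylic nickel intermediate, or poor facial control at C4. The fallback uses known reactions only, sets out from 11 and rejoins the route at 16. It relies on ring A carrying two identical benzyloxy groups, so that the two benzylic carbons of ring B can exchange roles: the silyloxy-bearing carbon becomes the aryl-bearing C4 and the benzylic alkene carbon becomes C1. Mukaiyama hydration of 11 (Co(acac)2, PhSiH3, O2, THF) should place a hydroxyl on the benzylic alkene carbon and give (3R,4R)-6,7-bis(benzyloxy)-4-(tert-butyldimethylsilyloxy)-3-methyl-1,2,3,4-tetrahydronaphthalen-1-ol F1 (both carbinol epimers are usable). Dess–Martin oxidation should give (3R,4R)-6,7-bis(benzyloxy)-4-(tert-butyldimethylsilyloxy)-3-methyl-3,4-dihydronaphthalen-1(2H)-one F2. Enolate methylation (LiN(i-Pr)2, THF, −78 °C, then MeI) should enter trans to the neighbouring methyl and give (2R,3R,4R)-6,7-bis(benzyloxy)-4-(tert-butyldimethylsilyloxy)-2,3-dimethyl-3,4-dihydronaphthalen-1(2H)-one F3. TBAF should then free (2R,3R,4R)-6,7-bis(benzyloxy)-4-hydroxy-2,3-dimethyl-3,4-dihydronaphthalen-1(2H)-one F4. Friedel–Crafts alkylation of 1,2-dimethoxybenzene with F4 (BF3·OEt2, CH2Cl2, −40 °C) proceeds through the para-benzyloxy-stabilised benzylic cation; the arene should attack through its position para to a methoxy group and anti to the adjacent methyl, giving the all-trans 4-aryl tetralone, which is 16. Steps 7 and 8 then fall away.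

Step 10. What may go wrong: insufficient discrimination between the two phenols, or over-methylation to the dimethyl ether. The fallback runs from 17 back to 18 and reverses the order in which the two oxygens are addressed. The dianion of 17 (NaH, 2.1 equiv, DMSO) is treated with one equivalent of benzyl bromide, which should alkylate the less stabilised and therefore more nucleophilic C7 phenoxide to give (2R,3S,4R)-7-(benzyloxy)-4-(3,4-dimethoxyphenyl)-6-hydroxy-2,3-dimethyl-3,4-dihydronaphthalen-1(2H)-one F5. Methylation of the single remaining phenol (MeI, K2CO3, acetone) should give (2R,3S,4R)-7-(benzyloxy)-4-(3,4-dimethoxyphenyl)-6-methoxy-2,3-dimethyl-3,4-dihydronaphthalen-1(2H)-one F6, and hydrogenolysis (H2, Pd/C, EtOAc) should give 18.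

Step 4. What may go wrong: incomplete enantioselection on the bis(benzyloxy) substrate, which would carry through to the target, or acid-triggered loss of water from the electron-rich carbinol with aromatisation. The fallback runs from 7 back to 10 and replaces catalyst control by kinetic resolution. Ring opening with the achiral catalyst PdCl2(dppf) and Me2Zn (CH2Cl2, rt) should give racemic cis-6,7-bis(benzyloxy)-2-methyl-1,2-dihydronaphthalen-1-ol F7. Lipase-catalysed transesterification (Candida antarctica lipase B, vinyl acetate, MTBE) is expected, by the usual empirical preference of lipases for the (R) enantiomer of secondary aryl carbinols, to acylate the (1R,2R) enantiomer to (1R,2R)-6,7-bis(benzyloxy)-2-methyl-1,2-dihydronaphthalen-1-yl acetate F8. This is separated from the unreacted (1S,2S) alcohol and methanolysed (K2CO3, MeOH) to 10; if the enzyme preference were the reverse, 10 would be the unreacted alcohol.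

**Further compounds**

F1 | step 6 | (3R,4R)-6,7-bis(benzyloxy)-4-(tert-butyldimethylsilyloxy)-3-methyl-1,2,3,4-tetrahydronaphthalen-1-ol (C1 epimers) | c1ccccc1COc1cc2c(cc1OCc1ccccc1)[C@H](O[Si](C)(C)C(C)(C)C)[C@H](C)CC2O
F2 | step 6 | (3R,4R)-6,7-bis(benzyloxy)-4-(tert-butyldimethylsilyloxy)-3-methyl-3,4-dihydronaphthalen-1(2H)-one | c1ccccc1COc1cc2c(cc1OCc1ccccc1)[C@H](O[Si](C)(C)C(C)(C)C)[C@H](C)CC2=O
F3 | step 6 | (2R,3R,4R)-6,7-bis(benzyloxy)-4-(tert-butyldimethylsilyloxy)-2,3-dimethyl-3,4-dihydronaphthalen-1(2H)-one | c1ccccc1COc1cc2c(cc1OCc1ccccc1)[C@H](O[Si](C)(C)C(C)(C)C)[C@H](C)[C@@H](C)C2=O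
F4 | step 6 | (2R,3R,4R)-6,7-bis(benzyloxy)-4-hydroxy-2,3-dimethyl-3,4-dihydronaphthalen-1(2H)-one | c1ccccc1COc1cc2c(cc1OCc1ccccc1)[C@H](O)[C@H](C)[C@@H](C)C2=O
F5 | step 10 | (2R,3S,4R)-7-(benzyloxy)-4-(3,4-dimethoxyphenyl)-6-hydroxy-2,3-dimethyl-3,4-dihydronaphthalen-1(2H)-one | Oc1cc2c(cc1OCc1ccccc1)C(=O)[C@H](C)[C@@H](C)[C@@H]2c1ccc(OC)c(OC)c1
F6 | step 10 | (2R,3S,4R)-7-(benzyloxy)-4-(3,4-dimethoxyphenyl)-6-methoxy-2,3-dimethyl-3,4-dihydronaphthalen-1(2H)-one | COc1cc2c(cc1OCc1ccccc1)C(=O)[C@H](C)[C@@H](C)[C@@H]2c1ccc(OC)c(OC)c1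
F7 | step 4 | racemic cis-6,7-bis(benzyloxy)-2-methyl-1,2-dihydronaphthalen-1-ol (1R,2R and 1S,2S, both drawn) | c1ccccc1COc1cc2c(cc1OCc1ccccc1)[C@H](O)[C@H](C)C=C2.c1ccccc1COc1cc2c(cc1OCc1ccccc1)[C@@H](O)[C@@H](C)C=C2
F8 | step 4 | (1R,2R)-6,7-bis(benzyloxy)-2-methyl-1,2-dihydronaphthalen-1-yl acetate | c1ccccc1COc1cc2c(cc1OCc1ccccc1)[C@H](OC(C)=O)[C@H](C)C=C2
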